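**Direct plan and its weak points**

A direct plan would set C3 first, by adding lithium ethoxyacetylide to the tert-butanesulfinyl imine of methyl 2-formyl-3-methoxybenzoate (using the enantiomer of the auxiliary that gives 3R) and closing the lactam, to give alkynyl isoindolinone A1.
Ring C would then be grown on that alkyne by heating A1 with spiro-cyclobutenone A2 (vinylketene/ynol ether [2+2], 4π opening, 6π closure) to spirodienone A3. Cleavage of the spiro-cyclopentene to dialdehyde A4, a twofold isopropylidene Wittig reaction and hydrolysis of the ethyl enol ether would finish.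
Weak point, the thermal cascade to A3: it would have to stop at a cyclohexadienone by a 6π closure onto a fully substituted carbon, at 110–135 °C, beside a free lactam N–H, with an excess of a ketene precursor that itself costs three steps; the whole plan hangs on a reaction without a close model.
Weak point, the prenyl groups carried as a cyclopentene: oxidative cleavage to A4 and two Wittig reactions only unmask what could be put in directly, and they run on a base-sensitive dialdehyde next to the C3–H.
Weak point, the early setting of C3 with a stoichiometric auxiliary: the centre would then have to survive the hot cascade, excess ylide and hydroxide, although its C3–N bond lies β to the dione (retro-aza-Michael), at the end of a nine-step linear run.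

**Retrosynthetic overview of the new route**

Ring C (C1'–C6') is read as a dearomatised orcinol: both C5'–CH2 bonds of the quaternary carbon are cut, so the precursor of the key step is a flat 2,6-dihydroxy-4-methylphenyl ring that takes up two prenyl bromides at C5' (alkylative dearomatisation).
C3' carries an allyl carboxylate inherited from orsellinic acid: it steers the C3–C1' bond formation to the carbon between the two hydroxyls, blocks C3' during the gem-diprenylation, and leaves as CO2 in the last step.
The C3–C1' bond and the only stereocentre come from a catalytic, stereoconvergent aza-Friedel–Crafts reaction of a racemic N,O-acetal (planar N-acyliminium ion) with the orsellinate.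
Ring order: ring B closes at N2–C3 on the benzonitrile fragment, ring C is never closed (it enters as an arene), and the two halves are joined at C3–C1'.
No ketene cascade, no masked prenyl groups, no oxidative cleavage or Wittig step; C3 is set two steps before the end and then meets only phenoxide-level base at or below room temperature and a mild deallylation.

Key step: step 5

Remarks: C3 is the stereocentre of the isoindolinone; in ring C, C1' is bound to C3, C2' is C–OH, C3' is CH, C4' is C–CH3, C5' is the quaternary carbon and C6' is C=O. The sense of induction of the chiral acid in step 4 is assigned by a test reaction.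

**Route**

Step 1
Reactants: 1 orsellinic acid (2,4-dihydroxy-6-methylbenzoic acid)
Product: 2 allyl 2,4-dihydroxy-6-methylbenzoate
Conditions: allyl bromide (1.1 equiv), KHCO3, DMF, rt
Reagents that add atoms: allyl bromide, C=CCBr
Why: Carboxylate O-alkylation (SN2) with a base too weak to ionise the phenols gives the allyl ester selectively, at a temperature at which orsellinic acid does not lose CO2.

Step 2
Reactants: 3 3-methoxybenzonitrile
Product: 5 2-formyl-3-methoxybenzonitrile, via aryllithium 4 (not isolated)
Conditions: lithium 2,2,6,6-tetramethylpiperidide (from 2,2,6,6-tetramethylpiperidine and n-BuLi), THF, −78 °C; DMF, −78 °C → 0 °C; 1 M HCl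
Reagents that add atoms: N,N-dimethylformamide, CN(C)C=O
Why: Directed ortho-metalation takes the C2–H that is acidified by both the nitrile and the methoxy group, the hindered amide base does not add to the nitrile, and the aryllithium is formylated by DMF.

Step 3
Reactants: 5 2-formyl-3-methoxybenzonitrile
Product: 7 3,4-dimethoxyisoindolin-1-one (racemic), via cyclic imidate 6 (not isolated)
Conditions: K2CO3 (0.2 equiv), MeOH, rt → 50 °C
Reagents that add atoms: methanol, CO
Why: The known base-catalysed tandem of hemiacetal formation, alkoxide addition to the nitrile and Dimroth-type rearrangement of the cyclic imidate (C–O cleavage, N–C closure) turns 2-formylbenzonitriles into 3-alkoxyisoindolinones; it closes ring B at N2–C3 and gives a racemic N,O-acetal whose configuration is erased in the next step.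

Step 4
Reactants: 2 allyl 2,4-dihydroxy-6-methylbenzoate, 7 3,4-dimethoxyisoindolin-1-one (racemic)
Product: 9 allyl 2,4-dihydroxy-3-[(1S)-7-methoxy-3-oxoisoindolin-1-yl]-6-methylbenzoate, via N-acyliminium ion 8 (not isolated)
Conditions: 2 (1.2 equiv), 3,3'-bis(2,4,6-triisopropylphenyl)-BINOL N-triflylphosphoramide (5 mol%, the enantiomer that furnishes (3S)-9), 5 Å MS, CH2Cl2–toluene, −20 °C → rt
Reagents that add atoms: none
Why: Enantioselective aza-Friedel–Crafts amidoalkylation, in which the chiral acid ionises both enantiomers of 7 to the planar N–H acyliminium ion 8, holds it as a hydrogen-bonded ion pair while binding a phenol O–H of 2, and delivers the carbon between the two hydroxyls (the position at which orsellinate esters take up electrophiles) to one face of C3, so that the racemate converges on (3S)-9 while the sieves bind the methanol.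

Step 5
Reactants: 9 allyl 2,4-dihydroxy-3-[(1S)-7-methoxy-3-oxoisoindolin-1-yl]-6-methylbenzoate, 10 prenyl bromide (1-bromo-3-methylbut-2-ene)
Product: 12 allyl 6-hydroxy-5-[(1S)-7-methoxy-3-oxoisoindolin-1-yl]-2-methyl-3,3-bis(3-methylbut-2-en-1-yl)-4-oxocyclohexa-1,5-diene-1-carboxylate, via monoprenyl arene 11 (not isolated)
Conditions: LiN(SiMe3)2 (2.05 equiv), THF–toluene, −78 → 0 °C; 10 (1.05 equiv), 0 °C; then LiN(SiMe3)2 (1.05 equiv), 10 (a second portion, 1.2 equiv), 0 °C → rt; 1 M HCl to pH 4, 0 °C
Reagents that add atoms: prenyl bromide (second equivalent of 10), CC(C)=CCBr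
Why: Alkylative dearomatisation with two equivalents of 10 in one flask: the dilithium bis-phenoxide of 9 is C-alkylated by the first equivalent (SN2) at C5', the only ring carbon that still bears hydrogen, the dienone tautomerises back to arene 11, and after the third equivalent of base the same carbon (ortho to O6', para to O2') is alkylated by the second equivalent, which can no longer re-aromatise and gives the lithium salt of vinylogous acid 12. The closest known reactions are the base-mediated gem-prenylation of acylphloroglucinols to the hop β-acids and the lithium amide-mediated dearomatisation of 3,5-dialkylorsellinate esters with allylic bromides at the carbon between C–OH and C–CH3. No ring is closed: ring C is the benzene ring of orsellinic acid, converted in this one operation into the cyclohexa-2,4-dienone with its quaternary C5' and both prenyl groups. No stereocentre is formed (C5' carries two equal groups), and C3 is not touched because no base beyond the phenoxide stoichiometry is ever present. The step needs C- over O-alkylation, C5' over C1' and C3', and no N-alkylation: the lithium contact ion pair in a solvent of low polarity favours ortho-C-attack, C3' is blocked by the ester and C1' by the branched isoindolinyl group, and dosing the base in two portions keeps the lactam N–H (far less acidic than either phenol) protonated. The second alkylation is driven by the strongly stabilised, hydrogen-bonded β-dicarbonyl enolate of 12, and any 9 or 11 left over by uneven proton transfer is funnelled to 12 by the same sequence.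

Step 6
Reactants: 12 allyl 6-hydroxy-5-[(1S)-7-methoxy-3-oxoisoindolin-1-yl]-2-methyl-3,3-bis(3-methylbut-2-en-1-yl)-4-oxocyclohexa-1,5-diene-1-carboxylate
Product: 14 (3S)-3-[2-hydroxy-4-methyl-5,5-bis(3-methylbut-2-en-1-yl)-6-oxocyclohexa-1,3-dien-1-yl]-4-methoxyisoindolin-1-one, via carboxylic acid 13 (not isolated)
Conditions: Pd(PPh3)4 (5 mol%), morpholine (5 equiv), THF, rt; then pyridine–AcOH, 60 °C; 1 M HCl to pH 4, 0 °C
Reagents that add atoms: none
Why: Tsuji–Trost deallylation (zerovalent palladium ionises the allyl ester and morpholine traps the π-allyl unit) frees vinylogous β-keto acid 13, whose C4' methyl allows an amine-catalysed shift of the C3'=C4' bond out of conjugation so that C3' becomes sp3 and CO2 leaves through the usual six-membered β-keto acid transition state (as in the Doebner decarboxylation of alkylidene malonic acids), while the prenyl alkenes carry no leaving group and are inert to the catalyst.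

**Compound list**

1 | orsellinic acid (2,4-dihydroxy-6-methylbenzoic acid) | Cc1cc(O)cc(O)c1C(=O)O | starting material
2 | allyl 2,4-dihydroxy-6-methylbenzoate | Cc1cc(O)cc(O)c1C(=O)OCC=C | intermediate
3 | 3-methoxybenzonitrile | COc1cccc(C#N)c1 | starting material
4 | (2-cyano-6-methoxyphenyl)lithium | [Li]c1c(OC)cccc1C#N | intermediate
5 | 2-formyl-3-methoxybenzonitrile | COc1cccc(C#N)c1C=O | intermediate
6 | 3,4-dimethoxy-2-benzofuran-1(3H)-imine (racemic cyclic imidate) | COC1OC(=N)c2cccc(OC)c12 | intermediate
7 | 3,4-dimethoxyisoindolin-1-one (racemic) | COC1NC(=O)c2cccc(OC)c12 | intermediate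
8 | 4-methoxy-1-oxo-1H-isoindol-2-ium (N–H acyliminium ion, paired with the chiral phosphoramide anion) | COc1cccc2c1C=[NH+]C2=O | intermediate
9 | allyl 2,4-dihydroxy-3-[(1S)-7-methoxy-3-oxoisoindolin-1-yl]-6-methylbenzoate | COc1cccc2c1[C@@H](c1c(O)cc(C)c(C(=O)OCC=C)c1O)NC2=O | intermediate
10 | prenyl bromide (1-bromo-3-methylbut-2-ene) | CC(C)=CCBr | starting material
11 | allyl 2,4-dihydroxy-3-[(1S)-7-methoxy-3-oxoisoindolin-1-yl]-6-methyl-5-(3-methylbut-2-en-1-yl)benzoate | COc1cccc2c1[C@@H](c1c(O)c(CC=C(C)C)c(C)c(C(=O)OCC=C)c1O)NC2=O | intermediate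
12 | allyl 6-hydroxy-5-[(1S)-7-methoxy-3-oxoisoindolin-1-yl]-2-methyl-3,3-bis(3-methylbut-2-en-1-yl)-4-oxocyclohexa-1,5-diene-1-carboxylate | COc1cccc2c1[C@@H](C1=C(O)C(C(=O)OCC=C)=C(C)C(CC=C(C)C)(CC=C(C)C)C1=O)NC2=O | intermediate
13 | 6-hydroxy-5-[(1S)-7-methoxy-3-oxoisoindolin-1-yl]-2-methyl-3,3-bis(3-methylbut-2-en-1-yl)-4-oxocyclohexa-1,5-diene-1-carboxylic acid | COc1cccc2c1[C@@H](C1=C(O)C(C(=O)O)=C(C)C(CC=C(C)C)(CC=C(C)C)C1=O)NC2=O | intermediate
14 | (3S)-3-[2-hydroxy-4-methyl-5,5-bis(3-methylbut-2-en-1-yl)-6-oxocyclohexa-1,3-dien-1-yl]-4-methoxyisoindolin-1-one | COc1cccc2c1[C@@H](C1=C(O)C=C(C)C(CC=C(C)C)(CC=C(C)C)C1=O)NC2=O | target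

**Step count and risks**

Total: 6 steps. Longest linear sequence: 5 steps (steps 2, 3, 4, 5, 6, from 3-methoxybenzonitrile).

Steps most likely to fail:

1. Step 5. The second, quaternary-forming alkylation may be outrun by O-alkylation of the hindered phenoxide, and any excess of base would open the way to N-alkylation. The fallback sets out from 11, which is then isolated after the first alkylation with one equivalent of 10, and comes back to the route at 12. The second prenyl group would be delivered by a sigmatropic shift instead of an SN2 reaction. The more acidic, non-chelated O6'–H of 11 would be etherified with 3-chloro-3-methylbut-1-yne (CuCl2 cat., DBU, MeCN, 0 °C) to allyl 2-hydroxy-3-[(1S)-7-methoxy-3-oxoisoindolin-1-yl]-6-methyl-5-(3-methylbut-2-en-1-yl)-4-[(2-methylbut-3-yn-2-yl)oxy]benzoate F1. Semi-hydrogenation (H2, one equivalent, lead-poisoned Pd/CaCO3, quinoline) would give the 1,1-dimethylallyl ether, allyl 2-hydroxy-3-[(1S)-7-methoxy-3-oxoisoindolin-1-yl]-6-methyl-5-(3-methylbut-2-en-1-yl)-4-[(2-methylbut-3-en-2-yl)oxy]benzoate F2. Heating in toluene at about 100 °C should start an aromatic Claisen rearrangement that transfers the group from O6' to the neighbouring C5' with allylic inversion, that is, as a normal prenyl group; the product cannot re-aromatise and should rest as the hydrogen-bonded vinylogous acid 12.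

2. Step 6. The double-bond shift that must precede loss of CO2 may be slow, and longer heating invites [3,3] shifts of the 5',5'-diprenyl dienone and erosion of C3 through reversible C3–N cleavage. The fallback sets out from 9 and comes back at 14; it removes the carboxyl group at the arene stage, where orsellinic acids decarboxylate easily, and lets bromine take over the blocking of C3'. Deallylation of 9 (Pd(PPh3)4, morpholine, THF) would give 2,4-dihydroxy-3-[(1S)-7-methoxy-3-oxoisoindolin-1-yl]-6-methylbenzoic acid F3, which on warming in aqueous dioxane should lose CO2 by ipso-protonation to (3S)-3-(2,6-dihydroxy-4-methylphenyl)-4-methoxyisoindolin-1-one F4. One equivalent of NBS (MeCN, −20 °C) would brominate the far more electron-rich resorcinol ring to (3S)-3-(3-bromo-2,6-dihydroxy-4-methylphenyl)-4-methoxyisoindolin-1-one F5. Gem-diprenylation as in step 5 (two equivalents of 10) at the one free carbon would give (3S)-3-[3-bromo-2-hydroxy-4-methyl-5,5-bis(3-methylbut-2-en-1-yl)-6-oxocyclohexa-1,3-dien-1-yl]-4-methoxyisoindolin-1-one F6. Hydrodebromination of this α-bromo enone (Pd(OAc)2, PPh3, HCO2Na, DMF, 50 °C) should then give 14.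

3. Step 4. Facial selectivity at the iminium carbon may be poor with a nucleophile that attacks through a doubly ortho-substituted carbon, and some attack through C5 or oxygen may compete. The fallback sets out from 2 and 7 and comes back at 9. An achiral acid (TsOH·H2O, 10 mol%, CH2Cl2, rt; the O-adducts revert under these conditions) would give racemic allyl 2,4-dihydroxy-3-(7-methoxy-3-oxoisoindolin-1-yl)-6-methylbenzoate F7, which would be resolved by preparative chromatography on a cellulose tris(3,5-dimethylphenylcarbamate) phase to give 9. The unwanted enantiomer, allyl 2,4-dihydroxy-3-[(1R)-7-methoxy-3-oxoisoindolin-1-yl]-6-methylbenzoate F8, should be racemised by DBU in warm toluene through reversible C3–N cleavage (ortho-quinone methide and amide) and returned to the separation.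

**Further compounds**

F1 | step 5 | allyl 2-hydroxy-3-[(1S)-7-methoxy-3-oxoisoindolin-1-yl]-6-methyl-5-(3-methylbut-2-en-1-yl)-4-[(2-methylbut-3-yn-2-yl)oxy]benzoate | COc1cccc2c1[C@@H](c1c(OC(C)(C)C#C)c(CC=C(C)C)c(C)c(C(=O)OCC=C)c1O)NC2=O
F2 | step 5 | allyl 2-hydroxy-3-[(1S)-7-methoxy-3-oxoisoindolin-1-yl]-6-methyl-5-(3-methylbut-2-en-1-yl)-4-[(2-methylbut-3-en-2-yl)oxy]benzoate | COc1cccc2c1[C@@H](c1c(OC(C)(C)C=C)c(CC=C(C)C)c(C)c(C(=O)OCC=C)c1O)NC2=O
F3 | step 6 | 2,4-dihydroxy-3-[(1S)-7-methoxy-3-oxoisoindolin-1-yl]-6-methylbenzoic acid | COc1cccc2c1[C@@H](c1c(O)cc(C)c(C(=O)O)c1O)NC2=O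
F4 | step 6 | (3S)-3-(2,6-dihydroxy-4-methylphenyl)-4-methoxyisoindolin-1-one | COc1cccc2c1[C@@H](c1c(O)cc(C)cc1O)NC2=O
F5 | step 6 | (3S)-3-(3-bromo-2,6-dihydroxy-4-methylphenyl)-4-methoxyisoindolin-1-one | COc1cccc2c1[C@@H](c1c(O)cc(C)c(Br)c1O)NC2=O
F6 | step 6 | (3S)-3-[3-bromo-2-hydroxy-4-methyl-5,5-bis(3-methylbut-2-en-1-yl)-6-oxocyclohexa-1,3-dien-1-yl]-4-methoxyisoindolin-1-one | COc1cccc2c1[C@@H](C1=C(O)C(Br)=C(C)C(CC=C(C)C)(CC=C(C)C)C1=O)NC2=O
F7 | step 4 | allyl 2,4-dihydroxy-3-(7-methoxy-3-oxoisoindolin-1-yl)-6-methylbenzoate (racemic) | COc1cccc2c1C(c1c(O)cc(C)c(C(=O)OCC=C)c1O)NC2=O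
F8 | step 4 | allyl 2,4-dihydroxy-3-[(1R)-7-methoxy-3-oxoisoindolin-1-yl]-6-methylbenzoate | COc1cccc2c1[C@H](c1c(O)cc(C)c(C(=O)OCC=C)c1O)NC2=O
A1 | direct plan | (3R)-3-(ethoxyethynyl)-4-methoxyisoindolin-1-one | COc1cccc2c1[C@@H](C#COCC)NC2=O
A2 | direct plan | 3-methylspiro[3.4]octa-2,6-dien-1-one | CC1=CC(=O)C12CC=CC2
A3 | direct plan | (3S)-3-(8-ethoxy-10-methyl-6-oxospiro[4.5]deca-2,7,9-trien-7-yl)-4-methoxyisoindolin-1-one | COc1cccc2c1[C@@H](C3=C(OCC)C=C(C)C4(CC=CC4)C3=O)NC2=O
A4 | direct plan | 3-ethoxy-2-[(1S)-7-methoxy-3-oxoisoindolin-1-yl]-5-methyl-6,6-bis(2-oxoethyl)cyclohexa-2,4-dien-1-one | COc1cccc2c1[C@@H](C3=C(OCC)C=C(C)C(CC=O)(CC=O)C3=O)NC2=O
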